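**Retrosynthetic overview**
- Feature used: C4 of ring C is a ketone carbon whose only carbon neighbours are C4a of ring A and C3, so it is cut out as carbon monoxide. This leaves ring A as a 2-iodophenol (iodine on the future C4a, free OH on the future C8a as O1, the C8 prenyl group and protected O5/O7 in place) and C3–C2–ring B as a terminal arylacetylene.
- Ring C is the only ring built: one palladium-catalysed carbonylative alkyne coupling with amine-mediated cyclisation forms C4a–C4, C4–C3 and O1–C2 and gives the flavone. Rings A and B are bought as phloroglucinol and 3-bromo-4-methoxybenzaldehyde.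
- The iodophenol: phloroglucinol, bis-MOM ether, diethylcarbamate, then two carbamate-directed ortho-metalations that put prenyl and iodine on either side of the future O1 (regiochemistry fixed by the directing group, not by electrophilic substitution), then hydrolysis. The alkyne: Stille prenylation, then Ohira–Bestmann homologation.
- Stereocentres come after the key step: enantioselective copper hydride 1,4-reduction sets C2 (2S flavanone), hydroxylation of the enolate anti to the aryl group sets C3 (2R,3R by CIP once C3 bears OH), then acid removes the MOM groups.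

Key step: step 8

Assumption: the sense of induction of the copper hydride catalyst on this flavone is assigned by analogy only. (S)-DTBM-SEGPHOS is written for hydride delivery to the C2 face that gives the 2S flavanone; the mirror-image ligand would be taken if the opposite sense were found. "Prenyl" means 3-methylbut-2-en-1-yl throughout.

**Step 1**
Reactants: 1 phloroglucinol (benzene-1,3,5-triol)
Product: 2 3,5-bis(methoxymethoxy)phenol
Conditions: MOMCl (2.0 equiv), i-Pr2NEt (2.2 equiv), DMF, 0 °C to rt; chromatography
Reagents that add atoms: chloromethyl methyl ether (MOMCl), COCCl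
Why: O-alkylation of the phenoxide by the hard α-chloro ether (Williamson-type MOM protection) with about two equivalents should give the bis-ether as the main component of a separable statistical mixture, the mono- and tris-ethers being recycled.

**Step 2**
Reactants: 2 3,5-bis(methoxymethoxy)phenol
Product: 3 3,5-bis(methoxymethoxy)phenyl N,N-diethylcarbamate
Conditions: NaH, THF, 0 °C; ClCONEt2, 0 °C to rt
Reagents that add atoms: N,N-diethylcarbamoyl chloride, CCN(CC)C(Cl)=O
Why: O-carbamoylation of the sodium phenoxide installs on the future O1 the strongest oxygen-based directing group for the two ortho-metalations that follow, while the MOM ethers are inert to base.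

**Step 3**
Reactants: 3 3,5-bis(methoxymethoxy)phenyl N,N-diethylcarbamate; 4 prenyl bromide (1-bromo-3-methylbut-2-ene)
Product: 7 3,5-bis(methoxymethoxy)-2-prenylphenyl N,N-diethylcarbamate, via aryllithium 5 (not isolated), via arylcopper 6 (not isolated)
Conditions: s-BuLi, TMEDA, THF, −78 °C; CuBr·SMe2, −78 to −40 °C; then 4, −40 to 0 °C
Reagents that add atoms: none
Why: Directed ortho-metalation in which the carbamate outranks OMOM, so lithiation should occur at C2 between carbamate and OMOM and not at C4 between the two OMOM groups, after which transmetalation to monovalent copper suppresses the anionic Fries shift and the arylcopper is alkylated at the primary carbon of prenyl bromide (SN2 allylation).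

**Step 4**
Reactants: 7 3,5-bis(methoxymethoxy)-2-prenylphenyl N,N-diethylcarbamate
Product: 9 2-iodo-3,5-bis(methoxymethoxy)-6-prenylphenyl N,N-diethylcarbamate, via aryllithium 8 (not isolated)
Conditions: s-BuLi, TMEDA, THF, −78 °C; I2 (1.05 equiv) in THF, −78 °C; aq. Na2S2O3
Reagents that add atoms: iodine, II
Why: Second directed ortho-metalation at the only remaining position next to the carbamate (C6, again flanked by OMOM), expected to be faster than lithiation at C4 or at the benzylic CH2 of the prenyl group, followed by iodinolysis of the aryllithium at a temperature at which the trisubstituted alkene is not attacked.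

**Step 5**
Reactants: 9 2-iodo-3,5-bis(methoxymethoxy)-6-prenylphenyl N,N-diethylcarbamate
Product: 10 2-iodo-3,5-bis(methoxymethoxy)-6-prenylphenol
Conditions: KOH, EtOH/H2O, reflux; then aq. NH4Cl to pH 6–7
Reagents that add atoms: none
Why: Base hydrolysis of the aryl carbamate (acyl substitution at the carbamate carbonyl) frees the phenol that becomes O1, under conditions to which the MOM ethers, the aryl iodide and the prenyl group are inert.

**Step 6**
Reactants: 11 3-bromo-4-methoxybenzaldehyde
Product: 12 4-methoxy-3-prenylbenzaldehyde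
Conditions: tributyl(prenyl)stannane, Pd(PPh3)4 (5 mol%), DMF, 100 °C
Reagents that add atoms: tributyl(3-methylbut-2-en-1-yl)stannane, CCCC[Sn](CCCC)(CCCC)CC=C(C)C
Why: Stille cross-coupling of the aryl bromide with the allylic stannane, which transfers the prenyl group through its unhindered α-carbon and tolerates the free aldehyde.

**Step 7**
Reactants: 12 4-methoxy-3-prenylbenzaldehyde
Product: 13 4-ethynyl-1-methoxy-2-prenylbenzene
Conditions: dimethyl (1-diazo-2-oxopropyl)phosphonate, K2CO3, MeOH, 0 °C to rt
Reagents that add atoms: dimethyl (1-diazo-2-oxopropyl)phosphonate, CC(=O)C(=[N+]=[N-])P(=O)(OC)OC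
Why: Ohira–Bestmann form of the Seyferth–Gilbert homologation, in which the diazomethylphosphonate anion released by methanolysis adds to the aldehyde and loss of dimethyl phosphate and N2 with a 1,2-hydrogen shift gives the terminal alkyne under conditions mild enough for the prenyl group.

**Step 8**
Reactants: 10 2-iodo-3,5-bis(methoxymethoxy)-6-prenylphenol; 13 4-ethynyl-1-methoxy-2-prenylbenzene; 14 carbon monoxide
Product: 17 5,7-bis(methoxymethoxy)-2-(4-methoxy-3-prenylphenyl)-8-prenyl-4H-chromen-4-one, via ynone 15 (not isolated), via enaminone 16 (not isolated)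
Conditions: PdCl2(PPh3)2 (5 mol%), CO (20 bar), Et2NH, 120 °C, autoclave
Reagents that add atoms: none
Why: Zerovalent palladium formed in situ inserts into the C–I bond of 10, CO insertion gives the aroylpalladium iodide, and amine-assisted coupling with alkyne 13 forms C4a–C4 and C4–C3 in ynone 15; diethylamine then adds to C2 of the ynone to give enaminone 16, and the ortho phenol attacks that carbon and expels the amine, forming O1–C2. The closest known reaction is the palladium-catalysed carbonylative coupling of 2-iodophenols with terminal arylacetylenes in a secondary amine to give flavones (carbonylative Sonogashira coupling with cyclisation). Ring C closes in the 6-endo mode, as an addition–elimination at the β-carbon of the enaminone (formally 6-endo-dig on the ynone). No stereocentre is formed. The step needs ring-size selectivity, flavone over the 5-exo aurone, and the amine secures this by making the amine-bearing C2 the only electrophilic carbon; it also needs closure through the right oxygen, which is guaranteed because only the hydroxyl between the iodine-bearing and prenyl-bearing carbons is free while the other ortho oxygen is a MOM ether, so the prenyl group must end at C8. The main competing process is capture of the hindered aroylpalladium species by diethylamine to give the amide, which the high concentration of alkyne is meant to outrun.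

**Step 9**
Reactants: 17 5,7-bis(methoxymethoxy)-2-(4-methoxy-3-prenylphenyl)-8-prenyl-4H-chromen-4-one
Product: 19 (2S)-5,7-bis(methoxymethoxy)-2-(4-methoxy-3-prenylphenyl)-8-prenylchroman-4-one, via silyl enol ether 18 (not isolated)
Conditions: Cu(OAc)2·H2O (5 mol%), (S)-DTBM-SEGPHOS (5.5 mol%), (EtO)2MeSiH, toluene, 0 °C to rt; then aq. citric acid, THF, 0 °C
Reagents that add atoms: none
Why: Copper hydride-catalysed asymmetric conjugate reduction, as known for chromones and other β,β-disubstituted enones, in which the bisphosphine-bound copper hydride delivers hydride to one face of C2 to set the 2S centre, the isolated prenyl alkenes do not react, and trapping of the enolate as silyl enol ether 18 shields C4 from 1,2-reduction and C2 from epimerisation until the mildly acidic work-up.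

**Step 10**
Reactants: 19 (2S)-5,7-bis(methoxymethoxy)-2-(4-methoxy-3-prenylphenyl)-8-prenylchroman-4-one
Product: 21 (2R,3R)-3-hydroxy-5,7-bis(methoxymethoxy)-2-(4-methoxy-3-prenylphenyl)-8-prenylchroman-4-one, via sodium enolate 20 (not isolated)
Conditions: NaN(SiMe3)2, THF, −78 °C; 2-(benzenesulfonyl)-3-phenyloxaziridine, −78 °C; AcOH quench at −78 °C
Reagents that add atoms: 2-(benzenesulfonyl)-3-phenyloxaziridine (Davis oxaziridine), O=S(=O)(c1ccccc1)N1OC1c1ccccc1
Why: Davis hydroxylation of a ketone enolate, in which the N-sulfonyloxaziridine transfers oxygen to C3 on the face opposite to the C2 aryl group to give the 2,3-trans ketol (the C2 descriptor changes from S to R only because C3 now outranks the aryl carbon), and which, unlike peracids or dioxiranes, does not epoxidise the prenyl alkenes.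

**Step 11**
Reactants: 21 (2R,3R)-3-hydroxy-5,7-bis(methoxymethoxy)-2-(4-methoxy-3-prenylphenyl)-8-prenylchroman-4-one
Product: 22 (2R,3R)-3,5,7-trihydroxy-2-(4-methoxy-3-prenylphenyl)-8-prenylchroman-4-one (CNP0233452.1)
Conditions: 3 M aq. HCl/MeOH (1:5), rt to 40 °C
Reagents that add atoms: none
Why: Acid-catalysed acetal exchange of the two aryl MOM ethers with methanol, run at the lowest acidity and temperature that cleave them so that the 7-OH does not add to the 8-prenyl alkene, frees both phenols without touching C2, C3 or the 4'-methyl ether.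

**Compound list**
1 | phloroglucinol | Oc1cc(O)cc(O)c1 | starting material
2 | 3,5-bis(methoxymethoxy)phenol | COCOc1cc(O)cc(OCOC)c1 | intermediate
3 | 3,5-bis(methoxymethoxy)phenyl N,N-diethylcarbamate | CCN(CC)C(=O)Oc1cc(OCOC)cc(OCOC)c1 | intermediate
4 | prenyl bromide (1-bromo-3-methylbut-2-ene) | CC(C)=CCBr | starting material
5 | 2-lithio derivative of 3 (aryllithium, not isolated) | CCN(CC)C(=O)Oc1cc(OCOC)cc(OCOC)c1[Li] | intermediate
6 | 2-cuprio derivative of 3 (arylcopper, not isolated) | CCN(CC)C(=O)Oc1cc(OCOC)cc(OCOC)c1[Cu] | intermediate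
7 | 3,5-bis(methoxymethoxy)-2-prenylphenyl N,N-diethylcarbamate | CCN(CC)C(=O)Oc1cc(OCOC)cc(OCOC)c1CC=C(C)C | intermediate
8 | 6-lithio derivative of 7 (aryllithium, not isolated) | CCN(CC)C(=O)Oc1c([Li])c(OCOC)cc(OCOC)c1CC=C(C)C | intermediate
9 | 2-iodo-3,5-bis(methoxymethoxy)-6-prenylphenyl N,N-diethylcarbamate | CCN(CC)C(=O)Oc1c(I)c(OCOC)cc(OCOC)c1CC=C(C)C | intermediate
10 | 2-iodo-3,5-bis(methoxymethoxy)-6-prenylphenol | Oc1c(I)c(OCOC)cc(OCOC)c1CC=C(C)C | intermediate
11 | 3-bromo-4-methoxybenzaldehyde | COc1ccc(C=O)cc1Br | starting material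
12 | 4-methoxy-3-prenylbenzaldehyde | COc1ccc(C=O)cc1CC=C(C)C | intermediate
13 | 4-ethynyl-1-methoxy-2-prenylbenzene | COc1ccc(C#C)cc1CC=C(C)C | intermediate
14 | carbon monoxide | [C-]#[O+] | starting material
15 | 1-[2-hydroxy-4,6-bis(methoxymethoxy)-3-prenylphenyl]-3-(4-methoxy-3-prenylphenyl)prop-2-yn-1-one (ynone, not isolated) | COc1ccc(C#CC(=O)c2c(O)c(CC=C(C)C)c(OCOC)cc2OCOC)cc1CC=C(C)C | intermediate
16 | (E)-3-(diethylamino)-1-[2-hydroxy-4,6-bis(methoxymethoxy)-3-prenylphenyl]-3-(4-methoxy-3-prenylphenyl)prop-2-en-1-one (enaminone, drawn as the E isomer, not isolated) | CCN(CC)/C(=C/C(=O)c1c(O)c(CC=C(C)C)c(OCOC)cc1OCOC)c1ccc(OC)c(CC=C(C)C)c1 | intermediate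
17 | 5,7-bis(methoxymethoxy)-2-(4-methoxy-3-prenylphenyl)-8-prenyl-4H-chromen-4-one | COc1ccc(-c2cc(=O)c3c(OCOC)cc(OCOC)c(CC=C(C)C)c3o2)cc1CC=C(C)C | intermediate
18 | (2S)-4-[diethoxy(methyl)silyloxy]-5,7-bis(methoxymethoxy)-2-(4-methoxy-3-prenylphenyl)-8-prenyl-2H-chromene (silyl enol ether, not isolated) | COc1ccc([C@H]2Oc3c(CC=C(C)C)c(OCOC)cc(OCOC)c3C(O[Si](C)(OCC)OCC)=C2)cc1CC=C(C)C | intermediate
19 | (2S)-5,7-bis(methoxymethoxy)-2-(4-methoxy-3-prenylphenyl)-8-prenylchroman-4-one | COc1ccc([C@H]2Oc3c(CC=C(C)C)c(OCOC)cc(OCOC)c3C(=O)C2)cc1CC=C(C)C | intermediate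
20 | sodium enolate of 19 (not isolated) | COc1ccc([C@H]2Oc3c(CC=C(C)C)c(OCOC)cc(OCOC)c3C([O-])=C2)cc1CC=C(C)C.[Na+] | intermediate
21 | (2R,3R)-3-hydroxy-5,7-bis(methoxymethoxy)-2-(4-methoxy-3-prenylphenyl)-8-prenylchroman-4-one | COc1ccc([C@H]2Oc3c(CC=C(C)C)c(OCOC)cc(OCOC)c3C(=O)[C@@H]2O)cc1CC=C(C)C | intermediate
22 | (2R,3R)-3,5,7-trihydroxy-2-(4-methoxy-3-prenylphenyl)-8-prenylchroman-4-one (CNP0233452.1) | COc1ccc([C@H]2Oc3c(CC=C(C)C)c(O)cc(O)c3C(=O)[C@@H]2O)cc1CC=C(C)C | target

**Step count**
Total: 11 steps. Longest linear sequence: 9 steps (steps 1–5, then 8–11); the alkyne branch (steps 6–7) joins at step 8.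

**Steps most likely to fail**

Step 8. The aroylpalladium intermediate carries two ortho substituents and may be captured by diethylamine (aminocarbonylation to the amide) faster than by the alkyne. Oxidative addition into the electron-rich, doubly flanked C–I bond may also be slow, and direct non-carbonylative coupling with cyclisation to a benzofuran may compete. The fallback brings in the C4 carbon from DMF instead of CO and builds the ynone stepwise. It sets out from 10 and 13. Phenol 10 is silylated (TBSCl, imidazole, DMF) to tert-butyl[2-iodo-3,5-bis(methoxymethoxy)-6-prenylphenoxy]dimethylsilane F1. Iodine–magnesium exchange (i-PrMgCl·LiCl, THF, 0 °C) and quenching with DMF should give 2-(tert-butyldimethylsilyloxy)-4,6-bis(methoxymethoxy)-3-prenylbenzaldehyde F2. Addition of the lithium acetylide of 13 (n-BuLi, THF, −78 °C) should give the racemic propargylic alcohol F3, and MnO2 in CH2Cl2 should oxidise it to the silyl-protected ynone F4. Buffered desilylation (TBAF, AcOH, THF, 0 °C) returns to the route at ynone 15, which is cyclised with Et2NH in EtOH at reflux to flavone 17.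

Step 9. C2 is the β-carbon of a vinylogous ester further deactivated by the 5- and 7-alkoxy groups, so hydride transfer may stall. 1,2-Reduction of the C4 carbonyl may take over, or facial discrimination between the aryl group and the ring oxygen may be insufficient. The fallback separates reduction from enantioselection. It sets out from 17: conjugate reduction with LiBH(s-Bu)3 (THF, −78 °C, buffered quench) should give the racemic flavanone F5. Kinetic resolution by asymmetric transfer hydrogenation (RuCl(p-cymene)[TsDPEN] of the antipode that reduces the 2R ketone faster, HCO2H/Et3N, EtOAc) should convert the unwanted enantiomer into the (2R,4R)-cis-flavan-4-ol F6. This is separated by chromatography and leaves the 2S ketone, which is compound 19.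

Step 10. The enolate may expel the C8a aryloxide (E1cB opening to the 2'-oxidochalcone) and reclose, eroding the C2 configuration. It may also add to the sulfonimine by-product, or the ketol may be oxidised further. The fallback avoids a metal enolate. It sets out from 19: soft enolisation (TBSOTf, Et3N, CH2Cl2, 0 °C) should give the tert-butyldimethylsilyl enol ether F7. One equivalent of dimethyldioxirane in acetone/CH2Cl2 at −78 °C (Rubottom oxidation, anti to the aryl group) should then give the (2R,3R)-3-(tert-butyldimethylsilyloxy) ketone F8 after silyl migration. The enol ether is far more electron-rich than the trialkyl-substituted prenyl alkenes, which is the basis for expecting it to react first. The conditions of step 11 (HCl, MeOH) then remove the silyl and MOM groups together, and the fallback rejoins the route at target 22.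

**Further compounds**
F1 | step 8 | tert-butyl[2-iodo-3,5-bis(methoxymethoxy)-6-prenylphenoxy]dimethylsilane | CC(C)(C)[Si](C)(C)Oc1c(I)c(OCOC)cc(OCOC)c1CC=C(C)C
F2 | step 8 | 2-(tert-butyldimethylsilyloxy)-4,6-bis(methoxymethoxy)-3-prenylbenzaldehyde | CC(C)(C)[Si](C)(C)Oc1c(C=O)c(OCOC)cc(OCOC)c1CC=C(C)C
F3 | step 8 | 1-[2-(tert-butyldimethylsilyloxy)-4,6-bis(methoxymethoxy)-3-prenylphenyl]-3-(4-methoxy-3-prenylphenyl)prop-2-yn-1-ol (racemic) | COc1ccc(C#CC(O)c2c(O[Si](C)(C)C(C)(C)C)c(CC=C(C)C)c(OCOC)cc2OCOC)cc1CC=C(C)C
F4 | step 8 | 1-[2-(tert-butyldimethylsilyloxy)-4,6-bis(methoxymethoxy)-3-prenylphenyl]-3-(4-methoxy-3-prenylphenyl)prop-2-yn-1-one | COc1ccc(C#CC(=O)c2c(O[Si](C)(C)C(C)(C)C)c(CC=C(C)C)c(OCOC)cc2OCOC)cc1CC=C(C)C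
F5 | step 9 | 5,7-bis(methoxymethoxy)-2-(4-methoxy-3-prenylphenyl)-8-prenylchroman-4-one (racemic) | COc1ccc(C2Oc3c(CC=C(C)C)c(OCOC)cc(OCOC)c3C(=O)C2)cc1CC=C(C)C
F6 | step 9 | (2R,4R)-5,7-bis(methoxymethoxy)-2-(4-methoxy-3-prenylphenyl)-8-prenylchroman-4-ol | COc1ccc([C@@H]2Oc3c(CC=C(C)C)c(OCOC)cc(OCOC)c3[C@H](O)C2)cc1CC=C(C)C
F7 | step 10 | (2S)-4-(tert-butyldimethylsilyloxy)-5,7-bis(methoxymethoxy)-2-(4-methoxy-3-prenylphenyl)-8-prenyl-2H-chromene | COc1ccc([C@H]2Oc3c(CC=C(C)C)c(OCOC)cc(OCOC)c3C(O[Si](C)(C)C(C)(C)C)=C2)cc1CC=C(C)C
F8 | step 10 | (2R,3R)-3-(tert-butyldimethylsilyloxy)-5,7-bis(methoxymethoxy)-2-(4-methoxy-3-prenylphenyl)-8-prenylchroman-4-one | COc1ccc([C@H]2Oc3c(CC=C(C)C)c(OCOC)cc(OCOC)c3C(=O)[C@@H]2O[Si](C)(C)C(C)(C)C)cc1CC=C(C)C
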